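## Structural features

The target is one cyclobutane ring in which all four carbons are CH stereocentres. C1 and C3 carry 2,4-dihydroxybenzoyl groups and C2 and C4 carry phenyl groups, the head-to-tail pattern of a chalcone dimer. The two aroyl groups are trans to each other across the ring, and so are the two phenyls. Each aroyl carbon therefore has one cis and one trans phenyl neighbour (C1 cis to the C4 phenyl, C3 cis to the C2 phenyl), which is the α-truxillic arrangement; the molecule has a centre of symmetry and is achiral. This is not the all-trans, lowest-strain isomer, and C1 and C3 are each flanked by phenyls on opposite faces, so neither approach control nor a simple stability argument fixes their configuration; that, not the ring itself, is the real difficulty. The fragile points are the enolisable C1–H and C3–H next to the aryl ketones (epimerisation, and retro-Michael opening of the strained 1,3-diacyl ring under base) and the oxidisable, nucleophilic resorcinol rings. The key step uses the fact that C2 sits between C1 and C3 and across from phenyl-bearing C4: with C2 as a ketone carbon this is a 3-phenylcyclobutanone with one-carbon oxygenated arms on both α-carbons, which a keteniminium (C2, C3) and a β-substituted styrene (C1, C4) assemble in a polar [2+2].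

## Logic of the disconnections

**18 ⇒ 16 + two 17.** The two carbonyl–aryl bonds are cut. Each 2,4-dihydroxyphenyl ketone is the retron of a Nencki-type acylation at C4 of 17, so the phenols and the enolisable aryl ketones exist only in the last flask. What remains, 16, is a centrosymmetric diacid and a known compound, so its configuration can be checked by comparison. The forward step must take up two molecules of 17, one per carboxyl group, and acylate on carbon without enolising C1 or C3.

**16 ⇒ 14 (through 15).** No skeletal bond is cut; the operation is inversion at one carboxyl-bearing carbon plus ester/acid interchange. The ring-forming chemistry delivers the two one-carbon arms cis to each other, whereas the target needs them trans, and an ester enolate is the mildest handle for inverting one centre. The gain is that 14 has both arms on one face and is reachable by steric control alone. The demand is that the equilibrium populates 15, that the enolate does not open the ring, and that 16 can be separated from its cis isomer.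

**14 ⇒ 13 ⇒ 12 ⇒ 11.** The O–CH3 bonds, then the oxidation level of the carboxyl carbons, then the O–Si bonds are removed. The carboxyl carbons travel as silyl-protected hydroxymethyl groups, so the ring carries no acidic or electrophilic carbon during the organometallic and cationic steps. The demand is an oxidation of two cis hydroxymethyl groups that does not stop at a bridged lactone.

**11 ⇒ 10 ⇒ 8 + 9.** The C2–H bond and then the C2–phenyl bond are cut. A ketone at C2 is the natural anchor for the second phenyl, and the resulting tertiary benzylic alcohol ionises easily. The gain is the loss of one phenyl and one stereocentre; 8 is a meso ketone with three centres. The demand is that hydride reaches the C2 cation anti to both arms and that the cation neither loses a proton nor takes hydride internally. For this reason the arms are silyl ethers: an ether with a benzylic C–H would place a hydride donor five atoms from the cationic carbon.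

**8 ⇒ 3 + 5 (through 7 and 6).** The C2–C1 and C3–C4 bonds are cut, which opens the ring into an amide-derived two-carbon unit (C2, C3) and an alkene (C1, C4). One step then builds the ring, two skeletal bonds and three stereocentres from two acyclic pieces of similar size. The demand is regiochemistry (C2 bonded to C1, not C4), trans relationships between the C4 phenyl and both arms, and a keteniminium that survives long enough to be trapped. The same hydride-shift argument applies to the keteniminium carbon, so the silyl ethers serve here too.

**3 ⇒ 2 ⇒ 1, and 5 ⇒ 4.** The amide C–N bond (back to an ester) and the two O–Si bonds are cut. Both partners then come from commercial 1 and commercial 4 by routine protection and aminolysis. The demand is only that aminolysis does not eliminate the β-silyloxy group.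

## Other disconnections considered

Alternative 1: The cut is at the C1–carbonyl and carbonyl–aryl bonds of one aroyl group while C1=C2 is an alkene. Cyclobutenyl triflate A2, carbon monoxide A4 and boronic acid A3 would be joined by Pd(PPh3)4 (zerovalent palladium: oxidative addition into the C–OTf bond, CO insertion, transmetalation, reductive elimination) to give cyclobutene diketone A1.
- In favour: the aryl ketone arrives at the correct oxidation level in one operation, and the four ring carbons with both phenyls trace back to the phenylketene dimer A5. On redox economy this alternative is the better plan, since the oxidation, esterification and saponification of steps 8–10 have no counterpart.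
- Against: A2 needs a full earlier round of triflation, carbonylation and reduction. Its C3–H is doubly activated (α to a ketone and allylic). The tetrasubstituted cyclobutene may undergo 4π ring opening at coupling temperature. The key step creates no stereocentre.
- Afterwards C1=C2 must be reduced with the two new hydrogens on opposite faces, which no syn hydrogenation gives. A conjugate reduction followed by protonation at C1 is needed, and that protonation occurs at a carbon flanked by phenyls on opposite faces. This is the same open configurational question as step 10 of the chosen route; on this point the two plans are equal. Four methyl ethers must then be cleaved.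
- Comparison: structurally, the chosen route makes the ring with three centres under steric control, whereas A1 arrives with one relationship set. Mechanistically, it is cross-coupling on a sensitive strained alkene against a polar cycloaddition. The step count is similar.

Alternative 2: The cut is at the C2–phenyl and C4–phenyl bonds. trans-Diamide A7 and two molecules of iodobenzene A8 under Pd(OAc)2 and AgOAc (divalent palladium: amide-directed C–H palladation through a five-membered palladacycle, oxidative addition of A8, reductive elimination) would give A6.
- In favour: each phenyl is delivered cis to the amide that directs it, so with a trans-diamide the α-truxillic pattern follows from the mechanism and not from an equilibrium. On stereochemical logic this is the better plan. It is also clearly shorter: hydrolysis of A6 gives 16 and joins the chosen route at step 11.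
- Against: each ring methylene of A7 lies between two directing amides on opposite faces. After the first arylation the second phenyl can be placed by the other amide (giving A6) or by the same amide on the same face, which would put the two phenyls cis, and nothing in the substrate enforces the former. Over-arylation is possible, and removing two quinolin-8-yl amide auxiliaries without epimerising C1 and C3 is demanding.
- Comparison: the ring is bought, not made; C–H activation replaces cycloaddition; step economy favours the alternative, and control of which C–H bond reacts second favours the chosen route.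

Alternative 3: The cut removes both benzene rings at C2 and C4. Diyne A10 and four molecules of acetylene A11 under CpCo(CO)2 (monovalent cobalt: cobaltacyclopentadiene formation, then alkyne insertion) would give A9, the tetra-O-methyl ether of the target.
- In favour: the key step makes no stereocentre and does not touch the ring carbons, so it cannot erode configuration already present. On stereochemical risk within the key step it is better than the chosen plan, which has to create three centres.
- Against: the whole stereochemical problem moves unchanged into A10, a tetrasubstituted cyclobutane with the same pattern and ethynyl in place of phenyl, so nothing is simplified. A10 has propargylic, ketone-activated C–H bonds prone to epimerisation and allene formation. Cotrimerisation of each terminal alkyne with two A11 competes with trimerisation of A11 alone and with oligomerisation of A10. Six C–C bonds are spent on two phenyl groups that the chosen route buys ready-made in 5 and 9. Four O-demethylations follow.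
- Comparison: structurally there is no gain; mechanistically it is a low-chemoselectivity metal-mediated cyclisation next to two aryl ketones; step economy is worse. Both plans need a final deprotection of some kind, and on that point they are about equal.

Key step: step 4

Remark: the target is read as the centrosymmetric, achiral diastereomer, so only relative configuration is at issue; all intermediates are meso or racemic, and the stereodescriptors in the SMILES of racemic compounds show one enantiomer.

## Route

Step 1
Reactants: 1 methyl 3-hydroxypropanoate
Product: 2 methyl 3-[(tert-butyldiphenylsilyl)oxy]propanoate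
Conditions: TBDPSCl, imidazole, DMF, rt
Reagents that add atoms: tert-butyl(chloro)diphenylsilane CC(C)(C)[Si](Cl)(c1ccccc1)c1ccccc1
Why: Imidazole-promoted O-silylation of the primary alcohol; this silyl ether has no hydridic C–H next to oxygen, is a poor Lewis base toward Tf2O and survives CF3CO2H, which a benzyl ether would not offer.

Step 2
Reactants: 2 methyl 3-[(tert-butyldiphenylsilyl)oxy]propanoate
Product: 3 3-[(tert-butyldiphenylsilyl)oxy]-N,N-dimethylpropanamide
Conditions: Me2NH·HCl, AlMe3, toluene, 0 °C → 50 °C; then aq. HCl
Reagents that add atoms: dimethylamine hydrochloride CNC.Cl
Why: Weinreb-type aminolysis; the aluminium amide formed from AlMe3 and the amine salt converts the ester directly into the dimethylamide and is too weakly basic to eliminate the β-silyloxy group.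

Step 3
Reactants: 4 (E)-cinnamyl alcohol
Product: 5 (E)-tert-butyl(cinnamyloxy)diphenylsilane
Conditions: TBDPSCl, imidazole, DMF, rt
Reagents that add atoms: tert-butyl(chloro)diphenylsilane CC(C)(C)[Si](Cl)(c1ccccc1)c1ccccc1
Why: O-silylation of the allylic alcohol; the (E) alkene is untouched, and the bulky, weakly basic silyl ether makes ionisation of the cinnamyl C–O bond under the electrophilic conditions of step 4 unlikely.

Step 4
Reactants: 3 3-[(tert-butyldiphenylsilyl)oxy]-N,N-dimethylpropanamide; 5 (E)-tert-butyl(cinnamyloxy)diphenylsilane
Product: 8 2,4-bis{[(tert-butyldiphenylsilyl)oxy]methyl}-3-phenylcyclobutan-1-one (both side chains trans to phenyl; meso), via keteniminium triflate 6 (not isolated), via cyclobutaniminium triflate 7 (not isolated)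
Conditions: Tf2O, ClCH2CH2Cl, −20 °C; then 5 (2.5 equiv), 2,4,6-collidine, 80 °C; then aq. NaHCO3, 40 °C
Reagents that add atoms: water O
Why: Tf2O O-triflylates amide 3 and collidine removes an α-proton to give keteniminium triflate 6; the alkene of 5 attacks the central carbon of 6 through its carbon remote from phenyl (C2–C1 bond), leaving a benzylic cation at C4 and an enamine at C2=C3. The enamine carbon C3 then collapses onto the cation (C3–C4 bond), closing the four-membered ring as cyclobutaniminium salt 7, which water hydrolyses to 8; this is the Ghosez keteniminium–alkene [2+2] cycloaddition to cyclobutanones, a stepwise polar process. The ring therefore closes by cation–enamine recombination, formally a 4-exo closure. Regiochemistry, the selectivity the step needs most, is secured by the phenyl of 5, which stabilises positive charge only at C4, so the iminium carbon ends between C1 and C3. C1 and C4 come out trans because the (E) geometry of 5 is carried through a ring closure faster than bond rotation, and trans is also the less strained arrangement. C3 is set in the closure with its arm away from the C4 phenyl, and since C1 and C3 are both α to the iminium and later the ketone, any cis isomer can relax to the all-trans compound; all three new centres are thus under steric control and 8 is meso. Chemoselectivity is helped by excess 5, by adding 5 only after Tf2O has been consumed by 3, and by silyl ethers that offer neither a hydridic C–H for a 1,5-hydride shift to the keteniminium carbon nor a basic oxygen.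

Step 5
Reactants: 8 2,4-bis{[(tert-butyldiphenylsilyl)oxy]methyl}-3-phenylcyclobutan-1-one; 9 phenylmagnesium bromide
Product: 10 2,4-bis{[(tert-butyldiphenylsilyl)oxy]methyl}-1,3-diphenylcyclobutan-1-ol (drawn as the epimer with hydroxyl cis to both side chains)
Conditions: CeCl3 (anhydrous), THF, −78 °C → −40 °C; then aq. NH4Cl
Reagents that add atoms: none
Why: Organocerium 1,2-addition (Imamoto conditions); weakly basic PhCeCl2 adds to the strained cyclobutanone faster than it enolises it, which avoids β-elimination of silanolate and α-epimerisation, and either carbinol epimer is acceptable because this centre is planarised in step 6.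

Step 6
Reactants: 10 2,4-bis{[(tert-butyldiphenylsilyl)oxy]methyl}-1,3-diphenylcyclobutan-1-ol
Product: 11 1,3-bis{[(tert-butyldiphenylsilyl)oxy]methyl}-2,4-diphenylcyclobutane (both side chains cis to the C2 phenyl and trans to the C4 phenyl; meso)
Conditions: Et3SiH, CF3CO2H, CH2Cl2, −40 °C → 0 °C
Reagents that add atoms: none
Why: Ionic hydrogenation; the acid ionises the tertiary benzylic alcohol and the silane traps the 1-phenylcyclobutyl cation, with the two bulky silyloxymethyl groups shielding one face so that hydride enters anti to them and the C2 phenyl ends cis to both arms and trans to the C4 phenyl.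

Step 7
Reactants: 11 1,3-bis{[(tert-butyldiphenylsilyl)oxy]methyl}-2,4-diphenylcyclobutane
Product: 12 (2,4-diphenylcyclobutane-1,3-diyl)dimethanol (hydroxymethyl groups cis to each other and to the C2 phenyl; meso)
Conditions: Bu4NF, THF, rt; then H2O
Reagents that add atoms: none
Why: Fluoride-induced cleavage of both silyl ethers; no stereocentre is involved.

Step 8
Reactants: 12 (2,4-diphenylcyclobutane-1,3-diyl)dimethanol
Product: 13 2,4-diphenylcyclobutane-1,3-dicarboxylic acid with cis carboxyl groups (both cis to the C2 phenyl)
Conditions: TEMPO (cat.), NaOCl (cat.), NaClO2, MeCN–phosphate buffer (pH 6.7), 35 °C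
Reagents that add atoms: sodium chlorite [Na+].[O-]Cl=O
Why: TEMPO-catalysed oxidation with chlorite as terminal oxidant (the chlorite variant of the Anelli oxidation) takes both primary alcohols to acids near neutral pH; chlorite traps each aldehyde as it forms, which limits closure of the cis hydroxy aldehyde to a bridged lactol, and no ring centre is touched.

Step 9
Reactants: 13 cis-2,4-diphenylcyclobutane-1,3-dicarboxylic acid
Product: 14 dimethyl 2,4-diphenylcyclobutane-1,3-dicarboxylate with cis ester groups
Conditions: MeOH, H2SO4 (cat.), reflux
Reagents that add atoms: methanol CO
Why: Fischer esterification in methanol as solvent, one molecule of methanol being taken up per carboxyl group; it provides the enolisable ester needed for step 10, and any epimerisation here is harmless because step 10 equilibrates the same centres.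

Step 10
Reactants: 14 dimethyl cis-2,4-diphenylcyclobutane-1,3-dicarboxylate
Product: 16 α-truxillic acid [(1α,2α,3β,4β)-2,4-diphenylcyclobutane-1,3-dicarboxylic acid; carboxyls trans; phenyls trans], via dimethyl α-truxillate 15 (not isolated)
Conditions: NaOMe (0.3 equiv), MeOH, reflux; then aq. NaOH, reflux; then aq. HCl; crystallisation from EtOH
Reagents that add atoms: sodium hydroxide [Na+].[OH-]
Why: Thermodynamic epimerisation α to an ester followed by saponification; methoxide interconverts 14 and 15 by inversion of one ester-bearing carbon, and since in 14 the C2 phenyl is wedged between two cis esters while in 15 each phenyl has one cis neighbour, 15 should be favoured or at least well populated, after which the centrosymmetric, sparingly soluble 16 should crystallise away from the more soluble 13, which is returned to step 9.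

Step 11
Reactants: 16 α-truxillic acid; 17 resorcinol
Product: 18 (2,4-diphenylcyclobutane-1,3-diyl)bis[(2,4-dihydroxyphenyl)methanone] with aroyl groups trans and phenyl groups trans (CNP0398987.2)
Conditions: 17 (2.5 equiv), BF3·OEt2, 85 °C; then aq. NaOAc
Reagents that add atoms: resorcinol (second molecule) Oc1cccc(O)c1
Why: Twofold Nencki-type Friedel–Crafts acylation of the phenol by the free diacid, one molecule of 17 being taken up per carboxyl group with loss of water; BF3 activates each carboxyl group and C-acylation occurs at C4 of resorcinol (para to one hydroxyl, ortho to the other), the ketone staying coordinated to boron until the acetate work-up, with temperature and time kept low to limit enolisation at C1 and C3.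

## Compound list

1 | methyl 3-hydroxypropanoate | COC(=O)CCO | starting material
2 | methyl 3-[(tert-butyldiphenylsilyl)oxy]propanoate | COC(=O)CCO[Si](c1ccccc1)(c1ccccc1)C(C)(C)C | intermediate
3 | 3-[(tert-butyldiphenylsilyl)oxy]-N,N-dimethylpropanamide | CN(C)C(=O)CCO[Si](c1ccccc1)(c1ccccc1)C(C)(C)C | intermediate
4 | (E)-cinnamyl alcohol | OC/C=C/c1ccccc1 | starting material
5 | (E)-tert-butyl(cinnamyloxy)diphenylsilane | c1ccccc1/C=C/CO[Si](c1ccccc1)(c1ccccc1)C(C)(C)C | intermediate
6 | N-{3-[(tert-butyldiphenylsilyl)oxy]prop-1-en-1-ylidene}-N-methylmethanaminium triflate (keteniminium triflate) | C[N+](C)=C=CCO[Si](c1ccccc1)(c1ccccc1)C(C)(C)C.[O-]S(=O)(=O)C(F)(F)F | intermediate (not isolated)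
7 | N-(2,4-bis{[(tert-butyldiphenylsilyl)oxy]methyl}-3-phenylcyclobutylidene)-N-methylmethanaminium triflate, both side chains trans to phenyl (cyclobutaniminium triflate) | CC(C)(C)[Si](c1ccccc1)(c1ccccc1)OC[C@@H]1C(=[N+](C)C)[C@H](CO[Si](c2ccccc2)(c2ccccc2)C(C)(C)C)[C@H]1c1ccccc1.[O-]S(=O)(=O)C(F)(F)F | intermediate (not isolated)
8 | 2,4-bis{[(tert-butyldiphenylsilyl)oxy]methyl}-3-phenylcyclobutan-1-one, both side chains trans to phenyl, meso | CC(C)(C)[Si](c1ccccc1)(c1ccccc1)OC[C@@H]1C(=O)[C@H](CO[Si](c2ccccc2)(c2ccccc2)C(C)(C)C)[C@H]1c1ccccc1 | intermediate
9 | phenylmagnesium bromide | Br[Mg]c1ccccc1 | starting material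
10 | 2,4-bis{[(tert-butyldiphenylsilyl)oxy]methyl}-1,3-diphenylcyclobutan-1-ol, hydroxyl cis to both side chains, the two phenyls cis | CC(C)(C)[Si](c1ccccc1)(c1ccccc1)OC[C@@H]1[C@@](O)(c2ccccc2)[C@H](CO[Si](c2ccccc2)(c2ccccc2)C(C)(C)C)[C@H]1c1ccccc1 | intermediate
11 | 1,3-bis{[(tert-butyldiphenylsilyl)oxy]methyl}-2,4-diphenylcyclobutane, side chains cis to the C2 phenyl and trans to the C4 phenyl, meso | CC(C)(C)[Si](c1ccccc1)(c1ccccc1)OC[C@@H]1[C@H](c2ccccc2)[C@H](CO[Si](c2ccccc2)(c2ccccc2)C(C)(C)C)[C@H]1c1ccccc1 | intermediate
12 | (2,4-diphenylcyclobutane-1,3-diyl)dimethanol, hydroxymethyl groups cis, meso | OC[C@@H]1[C@H](c2ccccc2)[C@H](CO)[C@H]1c1ccccc1 | intermediate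
13 | 2,4-diphenylcyclobutane-1,3-dicarboxylic acid, carboxyls cis to each other and to the C2 phenyl | OC(=O)[C@@H]1[C@H](c2ccccc2)[C@H](C(=O)O)[C@H]1c1ccccc1 | intermediate
14 | dimethyl 2,4-diphenylcyclobutane-1,3-dicarboxylate, esters cis | COC(=O)[C@@H]1[C@H](c2ccccc2)[C@H](C(=O)OC)[C@H]1c1ccccc1 | intermediate
15 | dimethyl α-truxillate (esters trans, phenyls trans) | COC(=O)[C@H]1[C@H](c2ccccc2)[C@H](C(=O)OC)[C@H]1c1ccccc1 | intermediate (not isolated)
16 | α-truxillic acid, (1α,2α,3β,4β)-2,4-diphenylcyclobutane-1,3-dicarboxylic acid | OC(=O)[C@H]1[C@H](c2ccccc2)[C@H](C(=O)O)[C@H]1c1ccccc1 | intermediate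
17 | resorcinol | Oc1cccc(O)c1 | starting material
18 | (2,4-diphenylcyclobutane-1,3-diyl)bis[(2,4-dihydroxyphenyl)methanone], aroyls trans, phenyls trans (CNP0398987.2) | O=C(c1ccc(O)cc1O)[C@H]1[C@H](c2ccccc2)[C@H](C(=O)c2ccc(O)cc2O)[C@H]1c1ccccc1 | target

## Step count and least certain steps

Total: 11 steps. Longest linear sequence: 10 steps (steps 1, 2, 4–11); step 3 is a one-step branch.

**Step 4 (key step).** The most likely failure is unproductive consumption of the keteniminium: self-condensation, or ionisation of its β-silyloxy group, may outrun capture by the 1,2-disubstituted, inductively deactivated alkene. The fallback keeps the same two ring bonds but builds the ring with a ketene and adds the second arm afterwards. It sets out from 5: cycloaddition with dichloroketene (Cl3CCOCl, Zn(Cu), Et2O) should give the dichlorocyclobutanone F1 with the carbonyl carbon on the carbon remote from phenyl. Zn in AcOH removes both chlorines to give the monosubstituted cyclobutanone F2. Kinetic deprotonation at the unsubstituted α-carbon (LiN(iPr)2, THF, −78 °C), aldol addition to monomeric formaldehyde and an aq. NH4Cl quench give the hydroxymethyl ketone F3, with the new arm trans to phenyl. Silylation (TBDPSCl, imidazole) returns to the route at 8.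

**Step 10.** The most likely failure is incomplete epimerisation: the equilibrium between 14 and 15 may not lie far enough toward 15, so each pass converts only part of the material and recycling becomes long. The fallback moves the inversion to the aryl ketone stage, where the larger acyl groups should penalise the cis arrangement more and enolisation is acid-catalysed. It sets out from 13: acylation of two molecules of 17 under the conditions of step 11 gives the cis-diketone F4. Acid-mediated enolisation (TsOH, toluene, 80 °C) equilibrates C1 and C3, and the centrosymmetric isomer is separated, returning to the route at 18.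

**Step 6.** The most likely failure is loss of configuration at the two flanking carbons by reversible proton loss from the benzylic cation (elimination to the cyclobutene and reprotonation). Competing delivery of hydride to the face syn to the arms, favoured by the transannular phenyl, is the second concern. The fallback replaces the cation by a radical. It sets out from 10: the lithium alkoxide (n-BuLi, THF, −78 °C) is acylated with methyl chlorooxalate to the methyl oxalate F5. Bu3SnH and AIBN in toluene at 110 °C then remove the oxygen by way of the tertiary benzylic radical, which takes hydrogen anti to the two silyloxymethyl groups, returning to the route at 11.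

**Step 11.** The most likely failure is partial epimerisation at C1 and C3 through enolisation of the boron-complexed ketones at 85 °C, together with incomplete second acylation of the hindered acid. The fallback separates acylation from phenol liberation and runs both cold. It sets out from 16: oxalyl chloride with catalytic DMF gives the bis(acid chloride) F6. Friedel–Crafts acylation of two molecules of 1,3-dimethoxybenzene (AlCl3, CH2Cl2, 0 °C) gives the tetra-O-methyl ether F7. BBr3 (CH2Cl2, −78 °C → rt; then H2O) cleaves the four methyl ethers, returning to the route at 18.

## Further compounds

F1 | step 4 | 4-{[(tert-butyldiphenylsilyl)oxy]methyl}-2,2-dichloro-3-phenylcyclobutan-1-one, side chain trans to phenyl, racemic | CC(C)(C)[Si](c1ccccc1)(c1ccccc1)OC[C@@H]1C(=O)C(Cl)(Cl)[C@H]1c1ccccc1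
F2 | step 4 | 2-{[(tert-butyldiphenylsilyl)oxy]methyl}-3-phenylcyclobutan-1-one, trans, racemic | CC(C)(C)[Si](c1ccccc1)(c1ccccc1)OC[C@@H]1C(=O)C[C@H]1c1ccccc1
F3 | step 4 | 2-{[(tert-butyldiphenylsilyl)oxy]methyl}-4-(hydroxymethyl)-3-phenylcyclobutan-1-one, both side chains trans to phenyl, racemic | CC(C)(C)[Si](c1ccccc1)(c1ccccc1)OC[C@@H]1C(=O)[C@H](CO)[C@H]1c1ccccc1
F4 | step 10 | (2,4-diphenylcyclobutane-1,3-diyl)bis[(2,4-dihydroxyphenyl)methanone], aroyls cis to each other and to the C2 phenyl | O=C(c1ccc(O)cc1O)[C@@H]1[C@H](c2ccccc2)[C@H](C(=O)c2ccc(O)cc2O)[C@H]1c1ccccc1
F5 | step 6 | 2,4-bis{[(tert-butyldiphenylsilyl)oxy]methyl}-1,3-diphenylcyclobutyl methyl oxalate, configuration as in 10 | CC(C)(C)[Si](c1ccccc1)(c1ccccc1)OC[C@@H]1[C@@](OC(=O)C(=O)OC)(c2ccccc2)[C@H](CO[Si](c2ccccc2)(c2ccccc2)C(C)(C)C)[C@H]1c1ccccc1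
F6 | step 11 | α-truxilloyl dichloride, (1α,2α,3β,4β)-2,4-diphenylcyclobutane-1,3-dicarbonyl dichloride | ClC(=O)[C@H]1[C@H](c2ccccc2)[C@H](C(=O)Cl)[C@H]1c1ccccc1
F7 | step 11 | (2,4-diphenylcyclobutane-1,3-diyl)bis[(2,4-dimethoxyphenyl)methanone], configuration of 18 | O=C(c1ccc(OC)cc1OC)[C@H]1[C@H](c2ccccc2)[C@H](C(=O)c2ccc(OC)cc2OC)[C@H]1c1ccccc1
A1 | alternative 1 | (2,4-diphenylcyclobut-1-ene-1,3-diyl)bis[(2,4-dimethoxyphenyl)methanone], trans, racemic | O=C(c1ccc(OC)cc1OC)C1=C(c2ccccc2)[C@H](C(=O)c2ccc(OC)cc2OC)[C@H]1c1ccccc1
A2 | alternative 1 | 3-(2,4-dimethoxybenzoyl)-2,4-diphenylcyclobut-1-en-1-yl trifluoromethanesulfonate, trans, racemic | FC(F)(F)S(=O)(=O)OC1=C(c2ccccc2)[C@H](C(=O)c2ccc(OC)cc2OC)[C@H]1c1ccccc1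
A3 | alternative 1 | (2,4-dimethoxyphenyl)boronic acid | COc1ccc(B(O)O)c(OC)c1
A4 | alternative 1 | carbon monoxide | [C-]#[O+]
A5 | alternative 1 | 2,4-diphenylcyclobutane-1,3-dione (phenylketene dimer, configuration labile) | O=C1C(c2ccccc2)C(=O)C1c1ccccc1
A6 | alternative 2 | 2,4-diphenyl-N1,N3-di(quinolin-8-yl)cyclobutane-1,3-dicarboxamide, configuration of 18 | O=C(Nc1cccc2cccnc12)[C@H]1[C@H](c2ccccc2)[C@H](C(=O)Nc2cccc3cccnc23)[C@H]1c1ccccc1
A7 | alternative 2 | trans-N1,N3-di(quinolin-8-yl)cyclobutane-1,3-dicarboxamide | O=C(Nc1cccc2cccnc12)[C@H]1C[C@H](C(=O)Nc2cccc3cccnc23)C1
A8 | alternative 2 | iodobenzene | Ic1ccccc1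
A9 | alternative 3 | (2,4-diphenylcyclobutane-1,3-diyl)bis[(2,4-dimethoxyphenyl)methanone], configuration of 18 | O=C(c1ccc(OC)cc1OC)[C@H]1[C@H](c2ccccc2)[C@H](C(=O)c2ccc(OC)cc2OC)[C@H]1c1ccccc1
A10 | alternative 3 | (2,4-diethynylcyclobutane-1,3-diyl)bis[(2,4-dimethoxyphenyl)methanone], aroyls trans, ethynyls trans | O=C(c1ccc(OC)cc1OC)[C@H]1[C@H](C#C)[C@H](C(=O)c2ccc(OC)cc2OC)[C@H]1C#C
A11 | alternative 3 | acetylene | C#C
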